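## Structural features

The target is a cis-fused hydroazulene: a cyclopentane (ring B: C1, C2, C3, C3a, C8a) shares the C3a–C8a bond with a cycloheptene (ring A: C3a, C4, C5, C6, C7, C8, C8a) that holds the trisubstituted C6=C7 double bond. Six stereocentres form one contiguous chain, C8–C8a–C1 on one side of the ring fusion and C4–C3a–C3 on the other; C8a is quaternary (methyl) between the oxygenated carbons C1 and C8, and C3 is a tertiary carbinol carrying isopropyl. The ring-fusion hydrogen, the angular methyl, the C1 hydroxyl, the isopropyl group and the C4 ester lie on one face, the C3 hydroxyl and the C8 ester on the other. The fragile groups are the two (Z)-2-methylbut-2-enoates, which isomerise to (E)-esters with base, nucleophilic catalysts or heat and can migrate to a free hydroxyl, and the allylic ester at C8. At the ketone oxidation level of the intermediates the tertiary C3 oxygen β to C4 is also at risk of elimination or retro-aldol cleavage. The real difficulty is the quaternary C8a inside a cis-fused five–seven system, together with telling apart three secondary hydroxyls (C1 free, C4 and C8 acylated) and setting C4 and C8. The key step uses the fact that C3a–C4(O)–C5 is a 2-oxyallyl unit and C8a–C8(O)–C7–C6 a 2-oxygenated diene, held together by the chain C1–C2–C3 of ring B, so that joining C3a to C8a and C5 to C6 makes both rings at once and leaves oxygen on C4 and C8.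

## Logic of the disconnections

**34 to 33.** The O1–Si bond is the last to be broken. Reason: O1 must stay masked while O4 and O8 are acylated, since three secondary hydroxyls cannot otherwise be told apart. Gain: selective acylation is no longer a problem. Demand: a non-basic desilylation, so that the (Z)-esters neither isomerise nor move to O1.

**33 to 30 and 31.** The two ester C–O bonds at O4 and O8 are cut together, which releases two molecules of 31. Reason: the unsaturated esters would not survive hydride or enolate chemistry, so they go on after the last reduction. Gain: 31 is commercial, both esters come from one operation, and the tertiary O3 needs no protection. Demand: acylation of two hindered alcohols without Z to E isomerisation.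

**30 to 29 to 28.** The C8–H and then the C4–H bond are cut, returning both carbinols to carbonyl groups. Reason: each carbonyl has its own control element, O3 for C4 (intramolecular delivery) and the ring conformation for C8. Gain: C4 and C8 become sp2. Demand: a reagent that reduces C4 only, then a 1,2-selective enone reduction, and no movement of the C6=C7 bond while C5 lies between two carbonyl systems.

**28 to 27 to 26.** The O3–Si bond is restored and the C6=C7 π bond removed. Reason: in 26 the enol ether at C8 marks C7, so dehydrogenation can only give C6=C7 and the C6 stereocentre needs no control. Gain: 26 is the direct product of the ring-forming step. Demand: the enol ether must be oxidised before anything hydrolyses it.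

**26 to 23.** C3a–C8a and C5–C6 are cut and both rings open. Reason: the two carbons that carry oxygen in ring A become the central carbons of an oxyallyl cation and of a 2-silyloxydiene. Gain: a bicycle with a quaternary carbon and four stereocentres becomes an open chain with two (C1, C3). Demand: C8a must bond anti to O1, C4 must end trans to isopropyl, the second bond must close through carbon, and the enol ether must survive the medium.

**23 to 21.** The C4–C5 bond is cut; C5 leaves as a chloromethyl anion equivalent and C4 becomes an amide carbonyl. Reason: a chloromethyl ketone cannot be carried through enolate formation at C8a, nor made by electrophilic chlorination once the electron-rich diene is present. Gain: the sensitive group appears one step before it is used. Demand: the carbenoid must add once and leave the enol ether alone.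

**21 to 19 to 18.** The O8–Si bond of the enol ether and the O1–Si bond are cut. Reason: the diene is made from the enone by α′-deprotonation; O1 is silylated first because a free aldol would not survive. Gain: return to a simple aldol adduct. Demand: deprotonation at the α′ methine, not at the γ methyl, and no loss of the β-silyloxy group.

**18 to 14 and 15.** The C1–C8a bond is cut (aldol). Reason: it joins the two halves and creates C1. Gain: 15 is commercial, and the second new centre (C8a) is irrelevant because it becomes sp2. Demand: reagent control of the aldehyde face, since C3 is quaternary and remote.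

**14 to 12 to 11 to 9 to 7.** Functional-group changes only: C1=O back to a terminal alkene, the O3–Si bond, the amide C–N bond, and the C4 acid back to a primary alcohol. Reason: the two arms on C3 are then an allyl and a 2-hydroxyethyl group, differentiated from the start. Gain: 7 is a simple 1,3-diol. Demand: oxidation of a primary alcohol next to a tertiary one and an alkene.

**7 to 6 to 5.** The C3a–H bond (hydride opening) and the C3–O bond (epoxide) are cut. Reason: a tertiary carbinol with two methylene arms is best reached from a trisubstituted allylic alcohol by asymmetric epoxidation; this is the one step that creates absolute configuration without an existing centre. Gain: no stereocentre remains. Demand: 5 must be geometrically pure.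

**5 to 3 and 4, then 3 to 1.** The C3–C2 bond is cut (alkenyl–allyl coupling), then C3–I and C3a–H (hydroalumination–iodination of an alkyne). Reason: this fixes the alkene geometry from a commercial alkynol. Gain: only 1 and 4, both commercial, remain. Demand: retention of geometry in the coupling.

## Other disconnections considered

Alternative 1: The cut is C8–C8a, in the retro sense of a Cope rearrangement that also re-forms C4–C6. Ring A opens to the divinylcyclopropane A1, in which the C3a=C8a double bond of a preformed ring B is one vinyl unit and an (E)-2-(4-methoxybenzyloxy)ethenyl group on the quaternary cyclopropane carbon C6 is the other. Forward, heating A1 would give the cyclohepta-1,4-diene A2 through a boat transition state.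
- In favour: the step is concerted and stereospecific, so C8 follows from the enol ether geometry and the quaternary C8a forms without a cationic intermediate. The trans diastereomer of A1 can epimerise thermally, so both converge. A2 already has C6=C7 in place and C8 at the alcohol level, which would spare steps 14 and 17 of the chosen plan; on these points it is the better plan.
- Against: A1 is a demanding target (tetrasubstituted cyclopentene bearing C1 and C3, a donor-substituted cyclopropane with a quaternary carbon, an enol ether). The C8a methyl is the inward substituent in the boat, so a high temperature and competing opening of the silyloxycyclopropane must be expected. The face of C8a that reacts depends on the cyclopropane configuration relative to ring B. C3a is sp2 in A2, so the ring-fusion hydrogen must still be introduced face-selectively.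
- Comparison: in mechanistic predictability the Cope route is superior to the stepwise cationic (4+3). On C3a the two are equal, since both depend on a late proton transfer next to C4. In structure and step economy the chosen plan is ahead: its precursor 23 is an open chain assembled by one aldol, whereas A1 needs ring B and the cyclopropane first and then forms one ring only.

Alternative 2: The cut removes C6 and C7 as a two-carbon unit (bonds C5–C6 and C7–C8), leaving the cis-fused diquinane 1,3-dione A3. Forward, irradiation of enolised A3 with propadiene A4 would give a methylenecyclobutanol that opens by retro-aldol to the cycloheptane-4,8-dione A5 (De Mayo reaction).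
- In favour: the ring fusion is fixed as cis before the key step, which is better than depending on equilibration. Both enols of A3 lead to the same constitution, both carbonyl oxygens arrive on C4 and C8, and the mechanism is well understood.
- Against: the cumulene must add with its central carbon on C5. A5 has an exocyclic methylene flanked by two equivalent CH2–C=O units, so isomerisation into the ring can give C6=C7 or C5=C6. The two ketones of A5 are not differentiated, whereas the chosen plan delivers C4 as a ketone and C8 as an enol ether. The quaternary C8a and the C1 and C3 centres must already be present in the strained dione, and a gaseous reagent under irradiation limits scale.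
- Comparison: equal or better on ring-fusion control and mechanistic reliability; weaker on regiochemical definition of the alkene and carbonyl groups afterwards. Step count is probably similar, since A3 needs its own ring construction but the expansion is one step.

Alternative 3: Only C5–C6 is cut. The precursor A6 is a fully substituted ring B. On C3a it carries a protected 3-hydroxypropanoic acid chain activated as an N-hydroxyphthalimide ester, and on C8a a protected carbinol bearing a (Z)-alkenyl iodide; all four oxygens are at their final oxidation level. Forward, cathodic reduction with NiCl2(dme) and 2,2'-bipyridine would decarboxylate the ester to the primary C5 radical and couple it with the alkenyl iodide unit of A6, closing ring A to the protected tetraol A7.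
- In favour: no stereocentre is created in or after the key step, the position and geometry of C6=C7 are fixed by the iodide, and the endgame is deprotection and acylation only, with the three secondary hydroxyls already told apart by their protecting groups. On late-stage stereocontrol and hydroxyl differentiation this is the better plan.
- Against: a seven-membered ring is closed by a radical/organonickel coupling that is far better established between two molecules than within one, so reduction of the radical, dimerisation and high dilution must be expected. The whole stereochemical burden (quaternary C8a with its C8 carbinol, C3a with its C4 carbinol, C1, C3) moves to a crowded cyclopentane built stepwise, which makes the route to A6 long.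
- Comparison: mechanistically, one C(sp3)–C(sp2) bond with no stereochemical event is simpler than the (4+3), and equal to it in placing the alkene. Structurally it gains one ring and one bond, against two rings, two bonds and three stereocentres in step 13. In step count the short endgame is outweighed by the linear preparation of A6.

Key step: step 13

**Remarks on the chemistry (assumptions, one line each)**
- Atoms carry the hydroazulene locants of the target (C1 to C8a) in all intermediates, open-chain ones included.
- Structure check: 23 and 26 map atom by atom onto the target; constitution and the spatial arrangement at C1 and C3 agree (C3 is R in the chain and S in the bicycle only through a change of CIP priorities).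
- Design of the precursor: the dienol oxygen carries triethylsilyl rather than a smaller silyl group (survival in step 12 and in the protic, basic medium of step 13; still oxidised by Pd(OAc)2), and the chloromethyl ketone is made last from a Weinreb amide, because the reverse order would require enolising C8 in the presence of the far more acidic chloro ketone.
- Sense of induction in step 9: (Z)-enol diisopinocampheylborinates of ethyl ketones are taken to add to the Re face of aldehydes with the (+)-reagent, so the (−)-reagent is specified for the Si face; if this enone behaves otherwise the antipodal reagent is used and nothing else changes.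
- Endgame order: C4 is reduced under delivery from O3 and only then C8, both before acylation, because reduction of C4 without delivery is expected to give the wrong epimer.

## Route

Step 1
Reactants: 1 4-methylpent-2-yn-1-ol
Product: 3 (2Z)-3-iodo-4-methylpent-2-en-1-ol, via cyclic alkenylalanate 2 (not isolated)
Conditions: NaAlH2(OCH2CH2OCH3)2, THF, 0 °C to rt; then I2, −78 °C
Reagents that add atoms: iodine, II
Why: Hydroxyl-directed trans-hydroalumination of a 2-alkyn-1-ol places aluminium on the distal alkyne carbon (future C3) in a five-membered alkoxyalanate, and iodinolysis with retention gives the (Z)-3-iodoallylic alcohol; this hydroalumination–iodination is standard for propargylic alcohols.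

Step 2
Reactants: 3 (2Z)-3-iodo-4-methylpent-2-en-1-ol; 4 allyltributylstannane (CH2=CHCH2SnBu3)
Product: 5 (2E)-3-(propan-2-yl)hexa-2,5-dien-1-ol
Conditions: Pd(PPh3)4 (5 mol %), CuI (10 mol %), DMF, 50 °C
Reagents that add atoms: none
Why: Stille coupling of an alkenyl iodide with an allylstannane under zerovalent palladium catalysis proceeds with retention of alkene geometry and tolerates the free hydroxyl; it forms the C3–C2 bond and fixes the allyl group cis to CH2OH, on which the sense of step 3 depends.

Step 3
Reactants: 5 (2E)-3-(propan-2-yl)hexa-2,5-dien-1-ol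
Product: 6 [(2S,3S)-3-(propan-2-yl)-3-(prop-2-en-1-yl)oxiran-2-yl]methanol
Conditions: Ti(OiPr)4 (10 mol %), L-(+)-diethyl tartrate (12 mol %), tBuOOH, 4 Å molecular sieves, CH2Cl2, −20 °C
Reagents that add atoms: tert-butyl hydroperoxide, CC(C)(C)OO
Why: Sharpless asymmetric epoxidation with the tetravalent titanium L-(+)-tartrate catalyst delivers oxygen to the face of this trisubstituted allylic alcohol that makes the quaternary epoxide carbon (C3) S; the isolated terminal alkene is not an allylic alcohol and should not react. This sets the absolute configuration of the tertiary C3–O centre.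

Step 4
Reactants: 6 [(2S,3S)-3-(propan-2-yl)-3-(prop-2-en-1-yl)oxiran-2-yl]methanol
Product: 7 (3R)-3-(propan-2-yl)hex-5-ene-1,3-diol
Conditions: NaAlH2(OCH2CH2OCH3)2, THF, 0 °C to rt
Reagents that add atoms: none
Why: Regioselective reductive epoxide opening: intramolecular hydride delivery from the alkoxyaluminate opens a 2,3-epoxy alcohol at C2 (future C3a) and leaves the quaternary C3–O bond untouched, so the 1,3-diol forms with retention at C3; this regiochemistry is established for this hydride.

Step 5
Reactants: 7 (3R)-3-(propan-2-yl)hex-5-ene-1,3-diol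
Product: 9 (3R)-3-hydroxy-3-(propan-2-yl)hex-5-enoic acid, via hydroxy aldehyde 8 (not isolated)
Conditions: TEMPO (cat.), PhI(OAc)2, CH3CN/H2O, rt
Reagents that add atoms: water, O
Why: Nitroxyl-catalysed oxidation with a hypervalent iodine co-oxidant takes a primary alcohol through the aldehyde hydrate to the acid in aqueous acetonitrile, while the tertiary alcohol and the alkene are inert; the carboxyl carbon is C4.

Step 6
Reactants: 9 (3R)-3-hydroxy-3-(propan-2-yl)hex-5-enoic acid
Product: 11 (3R)-3-hydroxy-N-methoxy-N-methyl-3-(propan-2-yl)hex-5-enamide, via benzotriazolyl ester 10 (not isolated)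
Conditions: EDC·HCl, 1-hydroxybenzotriazole, MeNHOMe·HCl, iPr2NEt, CH2Cl2, 0 °C to rt
Reagents that add atoms: N,O-dimethylhydroxylamine hydrochloride, CNOC.Cl
Why: Carbodiimide/hydroxybenzotriazole amide coupling; the hindered tertiary hydroxyl should not compete with the amine. The Weinreb amide is the masked acyl group that accepts the chloromethyl carbon in step 12.

Step 7
Reactants: 11 (3R)-3-hydroxy-N-methoxy-N-methyl-3-(propan-2-yl)hex-5-enamide
Product: 12 (3R)-N-methoxy-N-methyl-3-(propan-2-yl)-3-(triethylsilyloxy)hex-5-enamide
Conditions: Et3SiOTf, 2,6-lutidine, CH2Cl2, −78 to 0 °C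
Reagents that add atoms: triethylsilyl trifluoromethanesulfonate, CC[Si](CC)(CC)OS(=O)(=O)C(F)(F)F
Why: Silylation with a silyl triflate and a hindered pyridine base is the standard way to protect tertiary alcohols; the triethylsilyl ether blocks retro-aldol and oxygen capture of the later cation and is the more labile of the two alkyl silyl ethers, as step 15 requires.

Step 8
Reactants: 12 (3R)-N-methoxy-N-methyl-3-(propan-2-yl)-3-(triethylsilyloxy)hex-5-enamide
Product: 14 (3R)-N-methoxy-N-methyl-5-oxo-3-(propan-2-yl)-3-(triethylsilyloxy)pentanamide, via secondary ozonide 13 (not isolated)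
Conditions: O3, CH2Cl2, −78 °C; then PPh3, −78 °C to rt
Reagents that add atoms: ozone, [O-][O+]=O
Why: Ozonolysis of the monosubstituted alkene with reductive work-up gives the C1 aldehyde; amide and silyl ether are inert to ozone.

Step 9
Reactants: 14 (3R)-N-methoxy-N-methyl-5-oxo-3-(propan-2-yl)-3-(triethylsilyloxy)pentanamide; 15 (4E)-hex-4-en-3-one
Product: 18 (3R,5R,6S,8E)-5-hydroxy-N-methoxy-N,6-dimethyl-7-oxo-3-(propan-2-yl)-3-(triethylsilyloxy)dec-8-enamide, via boron dienolate 16 (not isolated), via boron aldolate 17 (not isolated)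
Conditions: (−)-Ipc2BOTf, iPr2NEt, CH2Cl2, −78 °C (15); then 14, −78 to −20 °C; H2O2, pH 7 buffer, MeOH
Reagents that add atoms: none
Why: The boron triflate and amine enolise the ethyl side of 15 to the (Z)-enol borinate, which adds through a chair transition state to give the syn aldol (diisopinocampheylboron aldol of an ethyl ketone); the chiral ligands select the Si face of the aldehyde and so set C1 as R, the remote quaternary C3 having little influence. The methyl-bearing carbon (future C8a) is also formed but becomes sp2 in step 11.

Step 10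
Reactants: 18 (3R,5R,6S,8E)-5-hydroxy-N-methoxy-N,6-dimethyl-7-oxo-3-(propan-2-yl)-3-(triethylsilyloxy)dec-8-enamide
Product: 19 (3R,5R,6S,8E)-5-(tert-butyldimethylsilyloxy)-N-methoxy-N,6-dimethyl-7-oxo-3-(propan-2-yl)-3-(triethylsilyloxy)dec-8-enamide
Conditions: tBuMe2SiOTf, 2,6-lutidine, CH2Cl2, −78 °C
Reagents that add atoms: tert-butyldimethylsilyl trifluoromethanesulfonate, CC(C)(C)[Si](C)(C)OS(=O)(=O)C(F)(F)F
Why: Standard silylation of a β-hydroxy ketone at low temperature, where retro-aldol does not compete; the bulky group is kept to the last step and serves as the facial control element at C8a in step 13.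

Step 11
Reactants: 19 (3R,5R,6S,8E)-5-(tert-butyldimethylsilyloxy)-N-methoxy-N,6-dimethyl-7-oxo-3-(propan-2-yl)-3-(triethylsilyloxy)dec-8-enamide
Product: 21 (3R,5R,6Z,8E)-5-(tert-butyldimethylsilyloxy)-N-methoxy-N,6-dimethyl-3-(propan-2-yl)-3,7-bis(triethylsilyloxy)deca-6,8-dienamide, via lithium dienolate 20 (not isolated)
Conditions: LiN(iPr)2, THF, −78 °C; then Et3SiCl, −78 to −40 °C
Reagents that add atoms: chlorotriethylsilane, CC[Si](Cl)(CC)CC
Why: Kinetic deprotonation of an enone by a lithium amide takes place at the α′ carbon (here the methine between C8 and C1) and not at the γ-methyl, and O-silylation of the cross-conjugated dienolate gives the 2-silyloxydiene; at −78 °C the β-silyloxy group should not be expelled and the much less acidic amide is not deprotonated. The enol ether also masks the C8 carbonyl for step 12; its geometry is of no consequence for step 13 (drawn Z).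

Step 12
Reactants: 21 (3R,5R,6Z,8E)-5-(tert-butyldimethylsilyloxy)-N-methoxy-N,6-dimethyl-3-(propan-2-yl)-3,7-bis(triethylsilyloxy)deca-6,8-dienamide
Product: 23 (4R,6R,7Z,9E)-6-(tert-butyldimethylsilyloxy)-1-chloro-7-methyl-4-(propan-2-yl)-4,8-bis(triethylsilyloxy)undeca-7,9-dien-2-one, via lithium tetrahedral adduct 22 (not isolated)
Conditions: ICH2Cl, MeLi·LiBr, THF, −78 °C; then aq. NH4Cl (buffered), −78 °C
Reagents that add atoms: chloroiodomethane, ClCI
Why: Chloromethyllithium, generated by iodine–lithium exchange in the presence of the substrate, adds once to a Weinreb amide (carbenoid homologation to an α-chloro ketone); the chelated adduct collapses only on work-up to the chloromethyl ketone. No other electrophile is present because C8 is an enol ether, and a triethylsilyl enol ether should not be cleaved by alkyllithium at −78 °C.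

Step 13
Reactants: 23 (4R,6R,7Z,9E)-6-(tert-butyldimethylsilyloxy)-1-chloro-7-methyl-4-(propan-2-yl)-4,8-bis(triethylsilyloxy)undeca-7,9-dien-2-one
Product: 26 (1R,3S,3aS,8aR)-1-(tert-butyldimethylsilyloxy)-6,8a-dimethyl-3-(propan-2-yl)-3,8-bis(triethylsilyloxy)-2,3,3a,5,6,8a-hexahydroazulen-4(1H)-one (C6 epimers), via oxyallyl cation 24 (not isolated), via monocyclic zwitterion 25 (not isolated)
Conditions: Et3N (3 equiv), CF3CH2OH/CH2Cl2, 0 °C to rt, 0.01 M
Reagents that add atoms: none
Why: Reversible deprotonation at C3a by Et3N and loss of chloride in the ionising alcohol give the 2-oxidoallyl cation 24 (C3a–C4–C5); the closest known reaction is the base-induced intramolecular (4+3) cycloaddition of α-chloro ketones carrying a tethered diene, which gives hydroazulenones. The enol ether carbon C8a bonds to the cation terminus C3a in a 5-exo-trig closure (ring B) to give 25, whose enolate carbon C5 then closes on C6 of the silyloxyallyl cation in a 7-endo-trig step (ring A); the course is expected to be stepwise or strongly asynchronous. At C8a, allylic 1,3-strain keeps the C1–H bond in the plane of the tetrasubstituted enol ether, so the C1 silyloxy group and the tether lie on opposite faces and the tethered cation can arrive only anti to the silyloxy group, which puts C8 trans and the methyl cis to O1. At C3a, the large oxyallyl residue (C4) avoids the isopropyl group on C3 in the five-membered transition state and ends cis to the smaller silyloxy group; the ring-fusion hydrogen is α to the C4 ketone, so the cis-fused isomer can be reached by equilibration in the same basic medium if it is not the kinetic product. C6 forms as a mixture and is erased in step 14. The step needs site selectivity (C8a to C3a and not to C5, secured because only this pairing gives a five-membered ring), carbon rather than oxygen closure in the second bond, and survival of the enol ether in the protic medium, for which the triethylsilyl group was chosen; the electron-rich silyloxydiene should capture the cation before solvent addition or Favorskii rearrangement. Oxygen is left where the target needs it, as a ketone at C4 and a regiodefined enol ether at C8.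

Step 14
Reactants: 26 (1R,3S,3aS,8aR)-1-(tert-butyldimethylsilyloxy)-6,8a-dimethyl-3-(propan-2-yl)-3,8-bis(triethylsilyloxy)-2,3,3a,5,6,8a-hexahydroazulen-4(1H)-one
Product: 27 (1R,3S,3aS,8aR)-1-(tert-butyldimethylsilyloxy)-6,8a-dimethyl-3-(propan-2-yl)-3-(triethylsilyloxy)-2,3,3a,8a-tetrahydroazulene-4,8(1H,5H)-dione
Conditions: Pd(OAc)2 (1.1 equiv), CH3CN, rt
Reagents that add atoms: none
Why: Saegusa–Ito oxidation: divalent palladium adds to the enol ether at C7 and β-hydride elimination can involve only the C6–H because C8a is quaternary, so the enone appears as C6=C7 and the C6 stereocentre is removed; either C6 epimer can reach a syn arrangement through the oxa-π-allyl complex.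

Step 15
Reactants: 27 (1R,3S,3aS,8aR)-1-(tert-butyldimethylsilyloxy)-6,8a-dimethyl-3-(propan-2-yl)-3-(triethylsilyloxy)-2,3,3a,8a-tetrahydroazulene-4,8(1H,5H)-dione
Product: 28 (1R,3S,3aS,8aR)-1-(tert-butyldimethylsilyloxy)-3-hydroxy-6,8a-dimethyl-3-(propan-2-yl)-2,3,3a,8a-tetrahydroazulene-4,8(1H,5H)-dione
Conditions: HF·pyridine, pyridine, THF, 0 °C
Reagents that add atoms: none
Why: Selective fluoride desilylation: a triethylsilyl ether is cleaved by buffered HF·pyridine faster than the hindered secondary tert-butyldimethylsilyl ether; the cold, weakly acidic conditions are chosen to leave the C6=C7 position and the β-hydroxy ketone intact.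

Step 16
Reactants: 28 (1R,3S,3aS,8aR)-1-(tert-butyldimethylsilyloxy)-3-hydroxy-6,8a-dimethyl-3-(propan-2-yl)-2,3,3a,8a-tetrahydroazulene-4,8(1H,5H)-dione
Product: 29 (1R,3S,3aR,4R,8aR)-1-(tert-butyldimethylsilyloxy)-3,4-dihydroxy-6,8a-dimethyl-3-(propan-2-yl)-2,3,3a,4,5,8a-hexahydroazulen-8(1H)-one
Conditions: Me4NBH(OAc)3, CH3CN/AcOH, −30 °C
Reagents that add atoms: none
Why: Evans–Saksena reduction: the C3 hydroxyl exchanges onto boron and hydride is delivered within the alkoxyborohydride; O3 and C4 are cis on ring B, so delivery is to the β face of C4 and should give the 4α-alcohol (4R). The C8 enone has no free hydroxyl within six-membered delivery distance and is not reduced intermolecularly by this reagent.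

Step 17
Reactants: 29 (1R,3S,3aR,4R,8aR)-1-(tert-butyldimethylsilyloxy)-3,4-dihydroxy-6,8a-dimethyl-3-(propan-2-yl)-2,3,3a,4,5,8a-hexahydroazulen-8(1H)-one
Product: 30 (1R,3S,3aR,4R,8R,8aS)-1-(tert-butyldimethylsilyloxy)-6,8a-dimethyl-3-(propan-2-yl)-1,2,3,3a,4,5,8,8a-octahydroazulene-3,4,8-triol
Conditions: NaBH4, CeCl3·7H2O, MeOH, −78 °C
Reagents that add atoms: none
Why: Luche reduction gives 1,2-addition to the enone; in the half-chair of ring A that keeps C3 and the angular methyl pseudo-equatorial, the C8a–C1 bond is pseudo-axial on the β face, and hydride should add anti to it from the α face to give the 8β-alcohol (8R).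

Step 18
Reactants: 30 (1R,3S,3aR,4R,8R,8aS)-1-(tert-butyldimethylsilyloxy)-6,8a-dimethyl-3-(propan-2-yl)-1,2,3,3a,4,5,8,8a-octahydroazulene-3,4,8-triol; 31 angelic acid, (2Z)-2-methylbut-2-enoic acid
Product: 33 (1R,3S,3aR,4R,8R,8aS)-1-(tert-butyldimethylsilyloxy)-3-hydroxy-6,8a-dimethyl-3-(propan-2-yl)-1,2,3,3a,4,5,8,8a-octahydroazulene-4,8-diyl bis[(2Z)-2-methylbut-2-enoate], via angelic mixed anhydride 32 (not isolated)
Conditions: 31 (3 equiv), 2,4,6-Cl3C6H2COCl (3 equiv), Et3N, toluene, rt; then 30, 75 °C
Reagents that add atoms: angelic acid (second equivalent of 31), C/C=C(/C)C(=O)O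
Why: Yamaguchi-type acylation: the mixed anhydride of angelic and 2,4,6-trichlorobenzoic acid in hot toluene without a nucleophilic catalyst is the established way to form angelates without Z to E isomerisation. Two molecules of 31 are consumed, one for each secondary hydroxyl (O4 and O8); the tertiary C3 hydroxyl does not react and O1 is still silylated.

Step 19
Reactants: 33 (1R,3S,3aR,4R,8R,8aS)-1-(tert-butyldimethylsilyloxy)-3-hydroxy-6,8a-dimethyl-3-(propan-2-yl)-1,2,3,3a,4,5,8,8a-octahydroazulene-4,8-diyl bis[(2Z)-2-methylbut-2-enoate]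
Product: 34 (1R,3S,3aR,4R,8R,8aR)-1,3-dihydroxy-6,8a-dimethyl-3-(propan-2-yl)-1,2,3,3a,4,5,8,8a-octahydroazulene-4,8-diyl bis[(2Z)-2-methylbut-2-enoate] (CNP0249167.1)
Conditions: HF·pyridine, THF, 0 °C to rt
Reagents that add atoms: none
Why: Fluoride desilylation under acidic conditions cleaves the remaining silyl ether without base, so neither isomerisation of the esters nor acyl migration from O8 to O1 is expected.

## Compound list

1 | 4-methylpent-2-yn-1-ol | CC(C)C#CCO | starting material
2 | sodium 2,2-bis(2-methoxyethoxy)-3-(propan-2-yl)-2,5-dihydro-1,2-oxaaluminol-2-uide (cyclic alkenylalanate, not isolated) | [Na+].COCCO[Al-]1(OCCOC)OCC=C1C(C)C | intermediate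
3 | (2Z)-3-iodo-4-methylpent-2-en-1-ol | OC/C=C(\I)C(C)C | intermediate
4 | allyltributylstannane | C=CC[Sn](CCCC)(CCCC)CCCC | starting material
5 | (2E)-3-(propan-2-yl)hexa-2,5-dien-1-ol | OC/C=C(\CC=C)C(C)C | intermediate
6 | [(2S,3S)-3-(propan-2-yl)-3-(prop-2-en-1-yl)oxiran-2-yl]methanol | OC[C@@H]1O[C@@]1(CC=C)C(C)C | intermediate
7 | (3R)-3-(propan-2-yl)hex-5-ene-1,3-diol | C=CC[C@](O)(C(C)C)CCO | intermediate
8 | (3R)-3-hydroxy-3-(propan-2-yl)hex-5-enal (not isolated) | C=CC[C@](O)(C(C)C)CC=O | intermediate
9 | (3R)-3-hydroxy-3-(propan-2-yl)hex-5-enoic acid | C=CC[C@](O)(C(C)C)CC(=O)O | intermediate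
10 | 1H-benzotriazol-1-yl (3R)-3-hydroxy-3-(propan-2-yl)hex-5-enoate (not isolated) | C=CC[C@](O)(C(C)C)CC(=O)On1nnc2ccccc12 | intermediate
11 | (3R)-3-hydroxy-N-methoxy-N-methyl-3-(propan-2-yl)hex-5-enamide | C=CC[C@](O)(C(C)C)CC(=O)N(C)OC | intermediate
12 | (3R)-N-methoxy-N-methyl-3-(propan-2-yl)-3-(triethylsilyloxy)hex-5-enamide | C=CC[C@](O[Si](CC)(CC)CC)(C(C)C)CC(=O)N(C)OC | intermediate
13 | (3R)-N-methoxy-N-methyl-3-(propan-2-yl)-3-(triethylsilyloxy)-4-(1,2,4-trioxolan-3-yl)butanamide (secondary ozonide, not isolated) | C1OC(C[C@](O[Si](CC)(CC)CC)(C(C)C)CC(=O)N(C)OC)OO1 | intermediate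
14 | (3R)-N-methoxy-N-methyl-5-oxo-3-(propan-2-yl)-3-(triethylsilyloxy)pentanamide | O=CC[C@](O[Si](CC)(CC)CC)(C(C)C)CC(=O)N(C)OC | intermediate
15 | (4E)-hex-4-en-3-one | C/C=C/C(=O)CC | starting material
16 | (2Z,4E)-hexa-2,4-dien-3-yl bis[(1R,2S,3R,5R)-2,6,6-trimethylbicyclo[3.1.1]heptan-3-yl]borinate (not isolated) | C/C=C(/C=C/C)OB([C@@H]1C[C@@H]2C[C@H]([C@H]1C)C2(C)C)[C@@H]1C[C@@H]2C[C@H]([C@H]1C)C2(C)C | intermediate
17 | O5-diisopinocampheylboryl derivative of 18 (boron aldolate, not isolated) | C/C=C/C(=O)[C@@H](C)[C@H](OB([C@@H]1C[C@@H]2C[C@H]([C@H]1C)C2(C)C)[C@@H]1C[C@@H]2C[C@H]([C@H]1C)C2(C)C)C[C@](O[Si](CC)(CC)CC)(C(C)C)CC(=O)N(C)OC | intermediate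
18 | (3R,5R,6S,8E)-5-hydroxy-N-methoxy-N,6-dimethyl-7-oxo-3-(propan-2-yl)-3-(triethylsilyloxy)dec-8-enamide | C/C=C/C(=O)[C@@H](C)[C@H](O)C[C@](O[Si](CC)(CC)CC)(C(C)C)CC(=O)N(C)OC | intermediate
19 | (3R,5R,6S,8E)-5-(tert-butyldimethylsilyloxy)-N-methoxy-N,6-dimethyl-7-oxo-3-(propan-2-yl)-3-(triethylsilyloxy)dec-8-enamide | C/C=C/C(=O)[C@@H](C)[C@H](O[Si](C)(C)C(C)(C)C)C[C@](O[Si](CC)(CC)CC)(C(C)C)CC(=O)N(C)OC | intermediate
20 | lithium dienolate of 19, deprotonated at C6 of the chain (not isolated; enolate geometry undefined) | C/C=C/C(O[Li])=C(C)[C@H](O[Si](C)(C)C(C)(C)C)C[C@](O[Si](CC)(CC)CC)(C(C)C)CC(=O)N(C)OC | intermediate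
21 | (3R,5R,6Z,8E)-5-(tert-butyldimethylsilyloxy)-N-methoxy-N,6-dimethyl-3-(propan-2-yl)-3,7-bis(triethylsilyloxy)deca-6,8-dienamide | C/C=C/C(O[Si](CC)(CC)CC)=C(\C)[C@H](O[Si](C)(C)C(C)(C)C)C[C@](O[Si](CC)(CC)CC)(C(C)C)CC(=O)N(C)OC | intermediate
22 | lithium alkoxide of the chloromethyl adduct of 21 at the amide carbon (not isolated; new centre undefined) | C/C=C/C(O[Si](CC)(CC)CC)=C(\C)[C@H](O[Si](C)(C)C(C)(C)C)C[C@](O[Si](CC)(CC)CC)(C(C)C)CC(O[Li])(CCl)N(C)OC | intermediate
23 | (4R,6R,7Z,9E)-6-(tert-butyldimethylsilyloxy)-1-chloro-7-methyl-4-(propan-2-yl)-4,8-bis(triethylsilyloxy)undeca-7,9-dien-2-one | C/C=C/C(O[Si](CC)(CC)CC)=C(\C)[C@H](O[Si](C)(C)C(C)(C)C)C[C@](O[Si](CC)(CC)CC)(C(C)C)CC(=O)CCl | intermediate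
24 | 2-oxidoallyl cation from 23 (C3a–C4–C5; not isolated) | C/C=C/C(O[Si](CC)(CC)CC)=C(\C)[C@H](O[Si](C)(C)C(C)(C)C)C[C@](O[Si](CC)(CC)CC)(C(C)C)C=C([O-])[CH2+] | intermediate
25 | ring-B zwitterion: cyclopentane with C4 enolate on C3a and silyloxyallyl cation on C8a (not isolated) | C/C=C/C(=[O+][Si](CC)(CC)CC)[C@@]1(C)[C@H](O[Si](C)(C)C(C)(C)C)C[C@](O[Si](CC)(CC)CC)(C(C)C)[C@H]1C([O-])=C | intermediate
26 | (1R,3S,3aS,8aR)-1-(tert-butyldimethylsilyloxy)-6,8a-dimethyl-3-(propan-2-yl)-3,8-bis(triethylsilyloxy)-2,3,3a,5,6,8a-hexahydroazulen-4(1H)-one (C6 epimers) | O=C1CC(C)C=C(O[Si](CC)(CC)CC)[C@@]2(C)[C@H](O[Si](C)(C)C(C)(C)C)C[C@](O[Si](CC)(CC)CC)(C(C)C)[C@@H]12 | intermediate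
27 | (1R,3S,3aS,8aR)-1-(tert-butyldimethylsilyloxy)-6,8a-dimethyl-3-(propan-2-yl)-3-(triethylsilyloxy)-2,3,3a,8a-tetrahydroazulene-4,8(1H,5H)-dione | O=C1CC(C)=CC(=O)[C@@]2(C)[C@H](O[Si](C)(C)C(C)(C)C)C[C@](O[Si](CC)(CC)CC)(C(C)C)[C@@H]12 | intermediate
28 | (1R,3S,3aS,8aR)-1-(tert-butyldimethylsilyloxy)-3-hydroxy-6,8a-dimethyl-3-(propan-2-yl)-2,3,3a,8a-tetrahydroazulene-4,8(1H,5H)-dione | O=C1CC(C)=CC(=O)[C@@]2(C)[C@H](O[Si](C)(C)C(C)(C)C)C[C@](O)(C(C)C)[C@@H]12 | intermediate
29 | (1R,3S,3aR,4R,8aR)-1-(tert-butyldimethylsilyloxy)-3,4-dihydroxy-6,8a-dimethyl-3-(propan-2-yl)-2,3,3a,4,5,8a-hexahydroazulen-8(1H)-one | O[C@@H]1CC(C)=CC(=O)[C@@]2(C)[C@H](O[Si](C)(C)C(C)(C)C)C[C@](O)(C(C)C)[C@@H]12 | intermediate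
30 | (1R,3S,3aR,4R,8R,8aS)-1-(tert-butyldimethylsilyloxy)-6,8a-dimethyl-3-(propan-2-yl)-1,2,3,3a,4,5,8,8a-octahydroazulene-3,4,8-triol | O[C@@H]1CC(C)=C[C@@H](O)[C@@]2(C)[C@H](O[Si](C)(C)C(C)(C)C)C[C@](O)(C(C)C)[C@@H]12 | intermediate
31 | angelic acid, (2Z)-2-methylbut-2-enoic acid | C/C=C(/C)C(=O)O | starting material
32 | (2Z)-2-methylbut-2-enoic 2,4,6-trichlorobenzoic anhydride (not isolated) | C/C=C(/C)C(=O)OC(=O)c1c(Cl)cc(Cl)cc1Cl | intermediate
33 | (1R,3S,3aR,4R,8R,8aS)-1-(tert-butyldimethylsilyloxy)-3-hydroxy-6,8a-dimethyl-3-(propan-2-yl)-1,2,3,3a,4,5,8,8a-octahydroazulene-4,8-diyl bis[(2Z)-2-methylbut-2-enoate] | C/C=C(/C)C(=O)O[C@@H]1CC(C)=C[C@@H](OC(=O)/C(C)=C\C)[C@@]2(C)[C@H](O[Si](C)(C)C(C)(C)C)C[C@](O)(C(C)C)[C@@H]12 | intermediate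
34 | (1R,3S,3aR,4R,8R,8aR)-1,3-dihydroxy-6,8a-dimethyl-3-(propan-2-yl)-1,2,3,3a,4,5,8,8a-octahydroazulene-4,8-diyl bis[(2Z)-2-methylbut-2-enoate] | C/C=C(/C)C(=O)O[C@@H]1CC(C)=C[C@@H](OC(=O)/C(C)=C\C)[C@@]2(C)[C@H](O)C[C@](O)(C(C)C)[C@@H]12 | target

## Step count and least certain steps

Total: 19 steps. Longest linear sequence: 19 steps (1 to 34); 4, 15 and 31 enter as commercial materials.

**Step 13 (key step).** Most likely to go wrong: the second bond may close through the enolate oxygen instead of C5, or the intermediate cation may lose its silyl group before ring A closes; both follow from the stepwise course. Solvolysis of the enol ether, elimination of the C3 silyloxy group from the C3a enolate, or a trans ring fusion that needs equilibration are further risks. Fallback (from 23, back at 26): the two bonds are made in separate, known operations. Ionisation of 23 with Et3N in CF3CH2OH containing water is used for the first bond only; desilylation of the cation should give the monocyclic 1,4-diketone F1 (alkylation of a silyl enol ether by an oxyallyl cation). Kinetic deprotonation of the acetyl group of F1 (LiN(iPr)2, then Et3SiCl, THF, −78 °C; the enone has no α′ hydrogen because C8a is quaternary) gives the methyl ketone silyl enol ether F2. An intramolecular Mukaiyama–Michael addition (catalytic Et3SiOTf, CH2Cl2, −78 °C) then closes C5–C6 with silyl transfer to O8, which is 26.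

**Step 9.** Most likely to go wrong: poor facial selectivity at the aldehyde, since C1 depends on reagent control alone and the enolisation of an enone by the boron triflate may be less clean than that of a saturated ketone. Fallback (from 14, back at 19): C1 is set by crotylboration. (Z)-Crotyldiisopinocampheylborane from (+)-α-pinene (THF, −78 °C; NaBO3·4H2O) should add to the Si face of 14 to give the syn homoallylic alcohol F3. Silylation (tBuMe2SiOTf, 2,6-lutidine) gives the silyl ether F4, ozonolysis (O3; PPh3) the aldehyde F5, addition of (E)-CH3CH=CHMgBr at −78 °C (aldehyde before Weinreb amide) the allylic alcohol F6, and Dess–Martin oxidation gives 19.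

**Step 11.** Most likely to go wrong: deprotonation at the γ-methyl instead of the hindered α′ methine, or β-elimination of the C1 silyloxy group from the enolate. Fallback (from 18, back at 27): the free aldol 18 is converted into its dianion (LiN(iPr)2, 2.2 equiv, THF, −78 °C); the alkoxide cannot be eliminated and directs the base to the neighbouring α′ hydrogen. Silylation of both oxygens with tBuMe2SiOTf gives the bis(tert-butyldimethylsilyl) amide F7. Chloromethylation as in step 12 gives the chloromethyl ketone F8, ionisation as in step 13 the cycloadduct F9, and oxidation with Pd(OAc)2 under O2 in DMSO (conditions for less reactive silyl enol ethers) gives 27.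

**Step 16 (with step 15).** Most likely to go wrong: migration of the C6=C7 bond into conjugation with C4 during silyl removal or in the acetic acid medium, because C5 in 27 and 28 is activated by both carbonyl systems. Incomplete facial control, or some delivery from O3 to C8, is also possible. Fallback (from 26, back at 29): C4 is reduced before the double bond exists. HF·pyridine in THF removes the tertiary triethylsilyl group and hydrolyses the enol ether of 26 to the hydroxy diketone F10, in which nothing can migrate. Me4NBH(OAc)3 reduces C4 under delivery from O3 to the diol F11. Me3SiOTf/Et3N silylates both hydroxyls and the C8 ketone, which can enolise only toward C7, to give the tris(trimethylsilyl) compound F12. Pd(OAc)2 in CH3CN followed by citric acid in MeOH gives 29.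

**Step 17.** Most likely to go wrong: poor facial selectivity at C8, since the prediction depends on a conformational argument for a flexible seven-membered ring. Fallback (from 29, back at 34): C8 is reduced under delivery from O1. The only secondary hydroxyl of 29 is acylated with 32 to the mono-angelate F13. HF·pyridine frees O1 to give the diol F14. Me4NBH(OAc)3 delivers hydride from the α-oriented O1 to the α face of C8 to give the anti-1,3-diol, triol F15. Acylation of the allylic C8 hydroxyl with one equivalent of 32, in preference to the C1 hydroxyl that is cis to the angular methyl, gives 34; this last selectivity is the weak point of the fallback.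

**Step 18.** Most likely to go wrong: isomerisation of the (Z)-acyl group to the (E)-isomer during activation or heating, and incomplete acylation of one of the two hindered alcohols, each of which needs its own molecule of 32. Fallback (from 30, back at 33): the (Z)-double bonds are made on the substrate. Esterification of both secondary hydroxyls of 30 with two equivalents of 2-[bis(2,2,2-trifluoroethoxy)phosphoryl]propanoic acid (N,N′-dicyclohexylcarbodiimide, 4-dimethylaminopyridine) gives the bis(phosphonopropanoate) F16. A twofold Still–Gennari olefination with acetaldehyde (KN(SiMe3)2, 18-crown-6, THF, −78 °C) gives 33.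

## Further compounds

F1 | step 13 | (2E)-1-[(1R,2S,3S,5R)-2-acetyl-5-(tert-butyldimethylsilyloxy)-1-methyl-3-(propan-2-yl)-3-(triethylsilyloxy)cyclopentyl]but-2-en-1-one | C/C=C/C(=O)[C@@]1(C)[C@H](O[Si](C)(C)C(C)(C)C)C[C@](O[Si](CC)(CC)CC)(C(C)C)[C@H]1C(C)=O
F2 | step 13 | (2E)-1-[(1R,2R,3S,5R)-5-(tert-butyldimethylsilyloxy)-1-methyl-3-(propan-2-yl)-3-(triethylsilyloxy)-2-[1-(triethylsilyloxy)ethenyl]cyclopentyl]but-2-en-1-one | C/C=C/C(=O)[C@@]1(C)[C@H](O[Si](C)(C)C(C)(C)C)C[C@](O[Si](CC)(CC)CC)(C(C)C)[C@H]1C(=C)O[Si](CC)(CC)CC
F3 | step 9 | (3R,5R,6R)-5-hydroxy-N-methoxy-N,6-dimethyl-3-(propan-2-yl)-3-(triethylsilyloxy)oct-7-enamide | C=C[C@@H](C)[C@H](O)C[C@](O[Si](CC)(CC)CC)(C(C)C)CC(=O)N(C)OC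
F4 | step 9 | (3R,5R,6R)-5-(tert-butyldimethylsilyloxy)-N-methoxy-N,6-dimethyl-3-(propan-2-yl)-3-(triethylsilyloxy)oct-7-enamide | C=C[C@@H](C)[C@H](O[Si](C)(C)C(C)(C)C)C[C@](O[Si](CC)(CC)CC)(C(C)C)CC(=O)N(C)OC
F5 | step 9 | (3R,5R,6S)-5-(tert-butyldimethylsilyloxy)-N-methoxy-N,6-dimethyl-7-oxo-3-(propan-2-yl)-3-(triethylsilyloxy)heptanamide | O=C[C@@H](C)[C@H](O[Si](C)(C)C(C)(C)C)C[C@](O[Si](CC)(CC)CC)(C(C)C)CC(=O)N(C)OC
F6 | step 9 | (3R,5R,6R,8E)-5-(tert-butyldimethylsilyloxy)-7-hydroxy-N-methoxy-N,6-dimethyl-3-(propan-2-yl)-3-(triethylsilyloxy)dec-8-enamide (C7 epimers) | C/C=C/C(O)[C@@H](C)[C@H](O[Si](C)(C)C(C)(C)C)C[C@](O[Si](CC)(CC)CC)(C(C)C)CC(=O)N(C)OC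
F7 | step 11 | (3R,5R,6Z,8E)-5,7-bis(tert-butyldimethylsilyloxy)-N-methoxy-N,6-dimethyl-3-(propan-2-yl)-3-(triethylsilyloxy)deca-6,8-dienamide | C/C=C/C(O[Si](C)(C)C(C)(C)C)=C(\C)[C@H](O[Si](C)(C)C(C)(C)C)C[C@](O[Si](CC)(CC)CC)(C(C)C)CC(=O)N(C)OC
F8 | step 11 | (4R,6R,7Z,9E)-6,8-bis(tert-butyldimethylsilyloxy)-1-chloro-7-methyl-4-(propan-2-yl)-4-(triethylsilyloxy)undeca-7,9-dien-2-one | C/C=C/C(O[Si](C)(C)C(C)(C)C)=C(\C)[C@H](O[Si](C)(C)C(C)(C)C)C[C@](O[Si](CC)(CC)CC)(C(C)C)CC(=O)CCl
F9 | step 11 | (1R,3S,3aS,8aR)-1,8-bis(tert-butyldimethylsilyloxy)-6,8a-dimethyl-3-(propan-2-yl)-3-(triethylsilyloxy)-2,3,3a,5,6,8a-hexahydroazulen-4(1H)-one (C6 epimers) | O=C1CC(C)C=C(O[Si](C)(C)C(C)(C)C)[C@@]2(C)[C@H](O[Si](C)(C)C(C)(C)C)C[C@](O[Si](CC)(CC)CC)(C(C)C)[C@@H]12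
F10 | step 16 | (1R,3S,3aS,8aR)-1-(tert-butyldimethylsilyloxy)-3-hydroxy-6,8a-dimethyl-3-(propan-2-yl)octahydroazulene-4,8-dione (C6 epimers) | O=C1CC(C)CC(=O)[C@@]2(C)[C@H](O[Si](C)(C)C(C)(C)C)C[C@](O)(C(C)C)[C@@H]12
F11 | step 16 | (1R,3S,3aR,4R,8aR)-1-(tert-butyldimethylsilyloxy)-3,4-dihydroxy-6,8a-dimethyl-3-(propan-2-yl)octahydroazulen-8(1H)-one (C6 epimers) | O[C@@H]1CC(C)CC(=O)[C@@]2(C)[C@H](O[Si](C)(C)C(C)(C)C)C[C@](O)(C(C)C)[C@@H]12
F12 | step 16 | (1R,3S,3aR,4R,8aR)-1-(tert-butyldimethylsilyloxy)-6,8a-dimethyl-3-(propan-2-yl)-3,4,8-tris(trimethylsilyloxy)-1,2,3,3a,4,5,6,8a-octahydroazulene (C6 epimers) | C[Si](C)(C)O[C@@H]1CC(C)C=C(O[Si](C)(C)C)[C@@]2(C)[C@H](O[Si](C)(C)C(C)(C)C)C[C@](O[Si](C)(C)C)(C(C)C)[C@@H]12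
F13 | step 17 | (1R,3S,3aR,4R,8aR)-1-(tert-butyldimethylsilyloxy)-3-hydroxy-6,8a-dimethyl-8-oxo-3-(propan-2-yl)-1,2,3,3a,4,5,8,8a-octahydroazulen-4-yl (2Z)-2-methylbut-2-enoate | C/C=C(/C)C(=O)O[C@@H]1CC(C)=CC(=O)[C@@]2(C)[C@H](O[Si](C)(C)C(C)(C)C)C[C@](O)(C(C)C)[C@@H]12
F14 | step 17 | (1R,3S,3aR,4R,8aR)-1,3-dihydroxy-6,8a-dimethyl-8-oxo-3-(propan-2-yl)-1,2,3,3a,4,5,8,8a-octahydroazulen-4-yl (2Z)-2-methylbut-2-enoate | C/C=C(/C)C(=O)O[C@@H]1CC(C)=CC(=O)[C@@]2(C)[C@H](O)C[C@](O)(C(C)C)[C@@H]12
F15 | step 17 | (1R,3S,3aR,4R,8R,8aR)-1,3,8-trihydroxy-6,8a-dimethyl-3-(propan-2-yl)-1,2,3,3a,4,5,8,8a-octahydroazulen-4-yl (2Z)-2-methylbut-2-enoate | C/C=C(/C)C(=O)O[C@@H]1CC(C)=C[C@@H](O)[C@@]2(C)[C@H](O)C[C@](O)(C(C)C)[C@@H]12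
F16 | step 18 | 4,8-bis{2-[bis(2,2,2-trifluoroethoxy)phosphoryl]propanoate} of 30 (epimers at the phosphonate-bearing carbons) | CC(C(=O)O[C@@H]1CC(C)=C[C@@H](OC(=O)C(C)P(=O)(OCC(F)(F)F)OCC(F)(F)F)[C@@]2(C)[C@H](O[Si](C)(C)C(C)(C)C)C[C@](O)(C(C)C)[C@@H]12)P(=O)(OCC(F)(F)F)OCC(F)(F)F
A1 | alternative 1 | ring-B cyclopentene (C3a=C8a; C1 tert-butyldimethylsilyl ether, C3 triethylsilyl ether) carrying on C3a a 2-[(E)-2-(4-methoxybenzyloxy)ethenyl]-2-methyl-1-(trimethylsilyloxy)cyclopropyl group (both cyclopropane diastereomers) | CC1=C(C2(O[Si](C)(C)C)CC2(C)/C=C/OCc3ccc(OC)cc3)[C@@](O[Si](CC)(CC)CC)(C(C)C)C[C@H]1O[Si](C)(C)C(C)(C)C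
A2 | alternative 1 | 1-(tert-butyldimethylsilyloxy)-3-isopropyl-8-(4-methoxybenzyloxy)-6,8a-dimethyl-3-(triethylsilyloxy)-4-(trimethylsilyloxy)-1,2,3,5,8,8a-hexahydroazulene | C[Si](C)(C)OC=1CC(C)=C[C@@H](OCc2ccc(OC)cc2)[C@@]3(C)[C@H](O[Si](C)(C)C(C)(C)C)C[C@](O[Si](CC)(CC)CC)(C(C)C)C13
A3 | alternative 2 | cis-fused 6-(tert-butyldimethylsilyloxy)-4-isopropyl-6a-methyl-4-(triethylsilyloxy)hexahydropentalene-1,3-dione (ring B plus a five-membered C4, C5, C8 dione ring) | O=C1CC(=O)[C@@]2(C)[C@H](O[Si](C)(C)C(C)(C)C)C[C@](O[Si](CC)(CC)CC)(C(C)C)[C@@H]12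
A4 | alternative 2 | propadiene | C=C=C
A5 | alternative 2 | 1-(tert-butyldimethylsilyloxy)-3-isopropyl-8a-methyl-6-methylene-3-(triethylsilyloxy)octahydroazulene-4,8-dione, cis-fused | O=C1CC(=C)CC(=O)[C@@]2(C)[C@H](O[Si](C)(C)C(C)(C)C)C[C@](O[Si](CC)(CC)CC)(C(C)C)[C@@H]12
A6 | alternative 3 | N-phthalimidoyl 3-(4-methoxybenzyloxy)propanoate attached through its C3 (future C4) to C3a of ring B, with C8a carrying the (Z)-3-iodo-1-(4-methoxybenzyloxy)but-2-enyl group; C1 tert-butyldimethylsilyl ether, C3 triethylsilyl ether | O=C(ON1C(=O)c2ccccc2C1=O)C[C@@H](OCc3ccc(OC)cc3)[C@@H]4[C@@](O[Si](CC)(CC)CC)(C(C)C)C[C@@H](O[Si](C)(C)C(C)(C)C)[C@]4(C)[C@H](OCc5ccc(OC)cc5)/C=C(/C)I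
A7 | alternative 3 | target tetraol as 4,8-bis(4-methoxybenzyl) ether, 1-tert-butyldimethylsilyl ether and 3-triethylsilyl ether | COc1ccc(CO[C@@H]2CC(C)=C[C@@H](OCc3ccc(OC)cc3)[C@@]4(C)[C@H](O[Si](C)(C)C(C)(C)C)C[C@](O[Si](CC)(CC)CC)(C(C)C)[C@@H]24)cc1
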